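**Retrosynthetic overview**

1. Target 14 ⇐ silyl ether 13 ⇐ tribromide 10 + two molecules of guaiazulene 11 in one palladium-catalysed operation: ring closure C3–C3a by C–H alkenylation, then C–H arylation of guaiazulene C3 at C2–Br and at C6–Br.
2. 10 ⇐ ynone 9 (anti addition of Br2) ⇐ monolithiated symmetric dibromide 5 + Weinreb amide 7; 5 ⇐ methyl 3,5-dibromo-4-methylbenzoate 1.
3. Order of rings: the benzene ring (from 1) and the two azulene bicycles (from 11) are bought intact; the only ring made is the five-membered enone ring C1–C2–C3–C3a–C7a, closed at C3–C3a in step 6.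
4. Enabling feature: the C7 methyl group blocks one ortho position of the aryl ketone, so C3a–H is the only aromatic C–H within reach of a palladium on C3. C3 is the β-carbon of the C2=C3 enone and holds the most reactive C–Br bond. C2 and C6 both end up bonded to the nucleophilic C3 of a guaiazulene, so both can be bromides.

Key step: step 6

Remark: the target SMILES carries no stereodescriptor and the molecule has no stereocentre; the two hindered aryl–azulenyl axes are assumed to need no control, so the only stereochemical element handled is the transient (E)-alkene of 10.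

**Step 1**
Reactants: 1 methyl 3,5-dibromo-4-methylbenzoate
Product: 3 2-(3,5-dibromo-4-methylphenyl)propan-2-ol, via methyl ketone 2 (not isolated)
Conditions: MeMgBr (3 equiv), THF, 0 °C to rt; aq NH4Cl
Reagents that add atoms: methylmagnesium bromide (two molecules add), C[Mg]Br
Why: Double Grignard addition to the ester (the methyl ketone formed first is more electrophilic and is consumed as it forms) should give the tertiary carbinol, the aryl bromides being inert to MeMgBr at this temperature.

**Step 2**
Reactants: 3 2-(3,5-dibromo-4-methylphenyl)propan-2-ol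
Product: 5 [2-(3,5-dibromo-4-methylphenyl)propan-2-yl]oxy(triethyl)silane, via potassium alkoxide 4 (not isolated)
Conditions: KH, THF, 0 °C; TESCl, 0 °C to rt
Reagents that add atoms: chlorotriethylsilane, CC[Si](Cl)(CC)CC
Why: O-Silylation of the pre-formed potassium alkoxide (silyl ether formation) should overcome the hindrance of the tertiary benzylic alcohol and removes the acidic proton before the organolithium and palladium steps.

**Step 3**
Reactants: 6 but-2-ynoic acid
Product: 7 N-methoxy-N-methylbut-2-ynamide
Conditions: MeNHOMe (free base), DCC, CH2Cl2, 0 °C to rt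
Reagents that add atoms: N,O-dimethylhydroxylamine, CNOC
Why: Carbodiimide-mediated amide coupling should give the Weinreb amide, the weakly nucleophilic amine not adding to the β-methylated alkyne.

**Step 4**
Reactants: 5 [2-(3,5-dibromo-4-methylphenyl)propan-2-yl]oxy(triethyl)silane; 7 N-methoxy-N-methylbut-2-ynamide
Product: 9 1-{3-bromo-2-methyl-5-[2-(triethylsilyloxy)propan-2-yl]phenyl}but-2-yn-1-one, via aryllithium 8 (not isolated)
Conditions: n-BuLi (1.0 equiv), THF, −78 °C; then 7 (1.1 equiv), −78 to −20 °C; aq NH4Cl
Reagents that add atoms: none
Why: Single bromine–lithium exchange on the symmetric dibromide (both bromides are equivalent and the monolithio species resists a second exchange at −78 °C) followed by Weinreb ketone synthesis should give the ynone, the chelated tetrahedral adduct preventing over-addition.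

**Step 5**
Reactants: 9 1-{3-bromo-2-methyl-5-[2-(triethylsilyloxy)propan-2-yl]phenyl}but-2-yn-1-one
Product: 10 (E)-2,3-dibromo-1-{3-bromo-2-methyl-5-[2-(triethylsilyloxy)propan-2-yl]phenyl}but-2-en-1-one
Conditions: Br2 (1.05 equiv), CH2Cl2, −20 to 0 °C, dark
Reagents that add atoms: bromine, BrBr
Why: Electrophilic anti addition of bromine across the alkyne through a bromonium ion should give the (E)-dibromide, the anti mode of addition setting the alkene geometry that places the C3 bromine cis to the aroyl group.

**Step 6**
Reactants: 10 (E)-2,3-dibromo-1-{3-bromo-2-methyl-5-[2-(triethylsilyloxy)propan-2-yl]phenyl}but-2-en-1-one; 11 guaiazulene (1,4-dimethyl-7-(propan-2-yl)azulene), of which two molecules are incorporated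
Product: 13 2,6-bis[3,8-dimethyl-5-(propan-2-yl)azulen-1-yl]-3,7-dimethyl-4-[2-(triethylsilyloxy)propan-2-yl]-1H-inden-1-one, via dibromoindenone 12 (not isolated)
Conditions: Pd(OAc)2 (10 mol %), PPh3 (20 mol %), KOAc (6 equiv), DMA, 90 °C; then 11 (2.5 equiv), 140 °C, same flask
Reagents that add atoms: guaiazulene (the second molecule of 11 that enters the product; the first stands under Reactants), Cc1ccc2c(C)ccc(C(C)C)cc1-2
Why: Proposed new method: zerovalent palladium should insert first into the C3–Br bond of 10, the β-bromide of the enone (a vinylogous acyl bromide, more reactive than the α-vinyl bromide and the aryl bromide flanked by a methyl group), and because the (E)-alkene holds this palladium cis to the aroyl group, acetate-assisted concerted metalation–deprotonation of the one free ortho C–H gives a six-membered palladacycle whose reductive elimination forms the C3–C3a bond. The closest known reaction type is the palladium-catalysed intramolecular direct arylation that turns 2-halobenzophenones into fluorenones, here with an alkenyl in place of an aryl halide and with two further bromides that must survive the first stage. The five-membered enone ring is the only ring closed, by C(sp2)–C(sp2) reductive elimination onto an unfunctionalised arene carbon from the six-membered palladacycle. Once 10 is consumed and guaiazulene is added, the same catalyst should insert into the C2–Br and C6–Br bonds of 12, and each organopalladium acetate should be attacked by one molecule of guaiazulene at C3, its most nucleophilic free position (C1 is methylated), as in the known direct C3-arylation of guaiazulene with aryl bromides under Pd(OAc)2 and KOAc in an amide solvent, so that two molecules of 11 enter the product and KOAc takes up three equivalents of HBr in all. No stereocentre is created. The step needs three selectivities: the site of the first oxidative addition (secured by the β-position of the C3 bromide), the site of C–H cleavage (secured by the C7 methyl group, which leaves C3a–H as the only ortho hydrogen, reached through a six-membered palladacycle in preference to the seven-membered one that the methyl C–H would need), and ring closure before intermolecular coupling together with C3 rather than C2 or C4-methyl arylation of guaiazulene (secured by adding 11 only after the first stage and by acetate without carbonate in DMA).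

**Step 7**
Reactants: 13 2,6-bis[3,8-dimethyl-5-(propan-2-yl)azulen-1-yl]-3,7-dimethyl-4-[2-(triethylsilyloxy)propan-2-yl]-1H-inden-1-one
Product: 14 2,6-bis[3,8-dimethyl-5-(propan-2-yl)azulen-1-yl]-4-(2-hydroxypropan-2-yl)-3,7-dimethyl-1H-inden-1-one
Conditions: HF·pyridine, pyridine, THF, 0 °C to rt
Reagents that add atoms: none
Why: Fluoride-driven cleavage of the Si–O bond (silyl ether deprotection) under pyridine-buffered conditions should free the tertiary alcohol without ionising it and without touching the indenone or the azulenes.

**Compound list**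

1 | methyl 3,5-dibromo-4-methylbenzoate | COC(=O)c1cc(Br)c(C)c(Br)c1 | starting material
2 | 1-(3,5-dibromo-4-methylphenyl)ethan-1-one (formed in the flask in step 1) | CC(=O)c1cc(Br)c(C)c(Br)c1 | intermediate
3 | 2-(3,5-dibromo-4-methylphenyl)propan-2-ol | CC(C)(O)c1cc(Br)c(C)c(Br)c1 | intermediate
4 | potassium 2-(3,5-dibromo-4-methylphenyl)propan-2-olate (formed in the flask in step 2) | CC(C)([O-])c1cc(Br)c(C)c(Br)c1.[K+] | intermediate
5 | [2-(3,5-dibromo-4-methylphenyl)propan-2-yl]oxy(triethyl)silane | CC[Si](CC)(CC)OC(C)(C)c1cc(Br)c(C)c(Br)c1 | intermediate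
6 | but-2-ynoic acid | CC#CC(=O)O | starting material
7 | N-methoxy-N-methylbut-2-ynamide | CC#CC(=O)N(C)OC | intermediate
8 | {3-bromo-2-methyl-5-[2-(triethylsilyloxy)propan-2-yl]phenyl}lithium (formed in the flask in step 4) | [Li]c1cc(C(C)(C)O[Si](CC)(CC)CC)cc(Br)c1C | intermediate
9 | 1-{3-bromo-2-methyl-5-[2-(triethylsilyloxy)propan-2-yl]phenyl}but-2-yn-1-one | CC#CC(=O)c1cc(C(C)(C)O[Si](CC)(CC)CC)cc(Br)c1C | intermediate
10 | (E)-2,3-dibromo-1-{3-bromo-2-methyl-5-[2-(triethylsilyloxy)propan-2-yl]phenyl}but-2-en-1-one | C/C(Br)=C(\Br)C(=O)c1cc(C(C)(C)O[Si](CC)(CC)CC)cc(Br)c1C | intermediate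
11 | guaiazulene, 1,4-dimethyl-7-(propan-2-yl)azulene | Cc1ccc2c(C)ccc(C(C)C)cc1-2 | starting material
12 | 2,6-dibromo-3,7-dimethyl-4-[2-(triethylsilyloxy)propan-2-yl]-1H-inden-1-one (formed in the flask in step 6) | CC1=C(Br)C(=O)c2c(C)c(Br)cc(C(C)(C)O[Si](CC)(CC)CC)c21 | intermediate
13 | 2,6-bis[3,8-dimethyl-5-(propan-2-yl)azulen-1-yl]-3,7-dimethyl-4-[2-(triethylsilyloxy)propan-2-yl]-1H-inden-1-one | CC1=C(c2cc(C)c3cc(C(C)C)ccc(C)c2-3)C(=O)c2c(C)c(-c3cc(C)c4cc(C(C)C)ccc(C)c3-4)cc(C(C)(C)O[Si](CC)(CC)CC)c21 | intermediate
14 | 2,6-bis[3,8-dimethyl-5-(propan-2-yl)azulen-1-yl]-4-(2-hydroxypropan-2-yl)-3,7-dimethyl-1H-inden-1-one (CNP0151235.0) | CC1=C(c2cc(C)c3cc(C(C)C)ccc(C)c2-3)C(=O)c2c(C)c(-c3cc(C)c4cc(C(C)C)ccc(C)c3-4)cc(C(C)(C)O)c21 | target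

**Step count**

Total step count: 7. Longest linear sequence: 6 steps (steps 1, 2, 4, 5, 6, 7); step 3 is a one-step side branch.

**Steps most likely to fail**

1. Step 6 (proposed new method).
 - What may go wrong: loss of the C2 bromide from the vinylpalladium intermediate (β-bromide elimination back to the alkyne); slow C–H palladation at the crowded position next to the silyloxyisopropyl group; oxidative addition into the aryl or α-vinyl bromide before the ring has closed; self-coupling of the dibromoindenone while no guaiazulene is present; arylation of guaiazulene at C2 or at its C4 methyl group instead of C3.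
 - Fallback, by known reaction types, closing the same bond stepwise: setting out from ynone 9, anti-hydrobromination with LiBr and AcOH in MeCN should give (Z)-3-bromo-1-aryl-but-2-en-1-one F1, in which no bromine sits next to the carbon that will carry palladium. Palladium-catalysed intramolecular direct C–H alkenylation, the alkenyl bromide counterpart of the fluorenone-forming cyclisation (Pd(OAc)2, PCy3·HBF4, K2CO3, PivOH, DMA, 100 °C), would close C3–C3a to give 6-bromo-3-methylindenone F2. Addition of Br2 to the C2=C3 bond would give trans-2,3-dibromoindanone F3, and dehydrobromination with K2CO3 in MeCN (loss of the C3 bromide through the C2 enolate) would come back to the route at dibromoindenone 12. Compound 12 is then isolated and taken to 13 with two equivalents of guaiazulene 11 under the second-stage conditions of step 6 alone.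

2. Step 4.
 - What may go wrong: double exchange; proton transfer from the ortho methyl group to the aryllithium; butylation of the aryllithium by the 1-bromobutane formed; conjugate addition to the ynamide.
 - Fallback: setting out from silyl ether 5, bromine–magnesium exchange with i-PrMgCl·LiCl (THF, 0 °C to rt) would give the less basic arylmagnesium chloride F4, which is formylated with DMF to aldehyde F5. Addition of 1-propynylmagnesium bromide (THF, 0 °C) would give racemic propargylic alcohol F6, and oxidation with MnO2 (CH2Cl2, rt) would come back to the route at ynone 9.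

3. Step 7.
 - What may go wrong: slow fluoride attack at the hindered tertiary silyl ether; under the forcing acidic fluoride this would call for, ionisation of the tertiary benzylic C–O bond with loss of water or protonation of the azulenes.
 - Fallback, leaving the protecting group out: setting out from carbinol 3, n-BuLi (2.1 equiv, THF, −78 °C) would give dilithio species F7 (lithium alkoxide plus aryllithium), which is acylated with Weinreb amide 7 to hydroxy ynone F8. Br2 would give hydroxy dibromoenone F9, and the conditions of step 6 applied to F9 and two equivalents of guaiazulene 11, through hydroxy dibromoindenone F10 (not isolated), would come back to the route at target 14 itself.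

**Further compounds**

F1 | step 6 | (Z)-3-bromo-1-{3-bromo-2-methyl-5-[2-(triethylsilyloxy)propan-2-yl]phenyl}but-2-en-1-one | C/C(Br)=C/C(=O)c1cc(C(C)(C)O[Si](CC)(CC)CC)cc(Br)c1C
F2 | step 6 | 6-bromo-3,7-dimethyl-4-[2-(triethylsilyloxy)propan-2-yl]-1H-inden-1-one | CC1=CC(=O)c2c(C)c(Br)cc(C(C)(C)O[Si](CC)(CC)CC)c21
F3 | step 6 | rac-(2R,3R)-2,3,6-tribromo-3,7-dimethyl-4-[2-(triethylsilyloxy)propan-2-yl]-2,3-dihydro-1H-inden-1-one (trans dibromide, one enantiomer drawn) | C[C@]1(Br)[C@H](Br)C(=O)c2c(C)c(Br)cc(C(C)(C)O[Si](CC)(CC)CC)c21
F4 | step 4 | {3-bromo-2-methyl-5-[2-(triethylsilyloxy)propan-2-yl]phenyl}magnesium chloride | Cl[Mg]c1cc(C(C)(C)O[Si](CC)(CC)CC)cc(Br)c1C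
F5 | step 4 | 3-bromo-2-methyl-5-[2-(triethylsilyloxy)propan-2-yl]benzaldehyde | O=Cc1cc(C(C)(C)O[Si](CC)(CC)CC)cc(Br)c1C
F6 | step 4 | rac-1-{3-bromo-2-methyl-5-[2-(triethylsilyloxy)propan-2-yl]phenyl}but-2-yn-1-ol | CC#CC(O)c1cc(C(C)(C)O[Si](CC)(CC)CC)cc(Br)c1C
F7 | step 7 | lithium 2-(3-bromo-5-lithio-4-methylphenyl)propan-2-olate | [Li]c1cc(C(C)(C)O[Li])cc(Br)c1C
F8 | step 7 | 1-[3-bromo-5-(2-hydroxypropan-2-yl)-2-methylphenyl]but-2-yn-1-one | CC#CC(=O)c1cc(C(C)(C)O)cc(Br)c1C
F9 | step 7 | (E)-2,3-dibromo-1-[3-bromo-5-(2-hydroxypropan-2-yl)-2-methylphenyl]but-2-en-1-one | C/C(Br)=C(\Br)C(=O)c1cc(C(C)(C)O)cc(Br)c1C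
F10 | step 7 | 2,6-dibromo-4-(2-hydroxypropan-2-yl)-3,7-dimethyl-1H-inden-1-one | CC1=C(Br)C(=O)c2c(C)c(Br)cc(C(C)(C)O)c21
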